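A direct plan would close the cyclobutane by an enantioselective [2+2] photocycloaddition of cyclohex-2-enone with isobutene to the cis-fused bicyclic ketone A1, add the three-carbon chain through the enol triflate, and open the six-membered ring by ozonolysis to the cis-acylcyclobutane A2.
A2 would be epimerised to the trans isomer A3, and the two chains would then be adjusted one group at a time before the final esterification with linoleic acid.
Weak point (a), the photocycloaddition: the absolute configuration of everything that follows would rest on a chiral Lewis acid used in large amount at −75 °C under irradiation with a condensed gas, with no later chance to raise the enantiomeric purity.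
Weak point (b), the base equilibration of A2 to A3: the second ring stereocentre would be left to a thermodynamic ratio, with separation and recycling of the cis isomer.
Weak point (c), the chain adjustment after ring opening: about seven steps (acetal on and off, methylenation, methyl addition, oxidation, silyl ether on and off) would add only two carbons, and the multi-stage ozonolysis would run on material that already carries the whole ring.

Plan of the new route
The ester C–O bond is cut last (linoleic acid plus a primary carbinol); the core is then not cut but reconnected, by joining the ketone carbon of the 3-oxobutyl chain (C4, terpene numbering) to the O-bearing CH2 of the pentenyl chain (C5) as a C=C bond.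
The feature that allows this: C4 and C5 hang from the two adjacent cyclobutane carbons (C1 and C9) on chains of three and four atoms, so the reconnection closes a nine-membered ring trans-fused to the cyclobutane, with the gem-dimethyl carbon C11 next to C1 and the methylidene C8=C13 next to C9. That is (−)-β-caryophyllene, a bulk terpene with exactly the (1R,9S) ring centres of the target.
Forward, no ring is built: the cyclobutane is bought, and the only ring event is the opening of the nine-membered ring by chemoselective ozonolysis of its strained endocyclic alkene, which copies the presumed biogenesis of 4,5-seco-caryophyllanes.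
Borohydride work-up gives a primary/secondary diol, a lipase acylates only the primary hydroxyl with linoleic acid, and oxidation of the secondary carbinol gives the target in three steps.
The weak steps cannot occur: there is no photocycloaddition and no catalyst-derived chirality, no ring centre is ever α to a carbonyl (nothing to equilibrate), both chains arrive complete (no carbon is added), and no protecting group is used.

Key step: step 1

Assumption: natural (−)-(E)-β-caryophyllene, sold in bulk from clove-leaf oil as the (1R,9S) enantiomer, is taken as a commercially available starting material. Any (Z)-isomer in it converges on the same product in step 1, and humulene-derived material is removed at the stage of diol 3.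

Step 1
Reactants: 1 (−)-β-caryophyllene, (1R,4E,9S)-4,11,11-trimethyl-8-methylidenebicyclo[7.2.0]undec-4-ene
Product: 3 4-[(1R,4S)-4-(5-hydroxypent-1-en-2-yl)-2,2-dimethylcyclobutyl]butan-2-ol (both carbinol epimers), via methoxy-hydroperoxide aldehyde 2 (not isolated)
Conditions: O3/O2 (1.0 equiv O3, Sudan Red 7B end point), CH2Cl2/MeOH 4:1, −78 °C; N2 purge; NaBH4 (4 equiv), −78 → 0 °C; aq. NH4Cl
Reagents that add atoms: ozone, [O-][O+]=O
Why: Ozone adds as an electrophilic 1,3-dipole to the trisubstituted endocyclic C4=C5 bond, the primary ozonide cycloreverts to the C5 aldehyde and the C4 carbonyl oxide, methanol traps the latter as methoxy hydroperoxide 2, and NaBH4 reduces the aldehyde and the peroxy ketal to the diol (Criegee ozonolysis with reductive work-up). The closest known reaction type is the selective ozonolysis of the most electron-rich alkene of a polyene to a dye end point. No ring is closed: the step opens the nine-membered ring and leaves the cyclobutane, bought with the terpene, as the only ring. The selectivity needed is endocyclic against exocyclic alkene, and the substrate secures it because the endocyclic alkene is trisubstituted and twisted by the strain of the (E)-cyclononene, whereas the methylidene is 1,1-disubstituted, unstrained and shielded by the adjacent ring carbon, so that one equivalent of ozone should be consumed by the former. The two ring stereocentres are neither broken nor made epimerisable (no carbonyl is ever α to the ring), so C9 (S) and C1 (R) of 1 should pass unchanged into the (S)- and (R)-centres of the target. The one new stereocentre, the carbinol carbon, forms without control as both epimers and is erased in step 3.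

Step 2
Reactants: 3 4-[(1R,4S)-4-(5-hydroxypent-1-en-2-yl)-2,2-dimethylcyclobutyl]butan-2-ol (both carbinol epimers); 4 (9Z,12Z)-octadeca-9,12-dienoic acid (linoleic acid, 1.05 equiv)
Product: 5 4-[(1S,2R)-2-(3-hydroxybutyl)-3,3-dimethylcyclobutyl]pent-4-en-1-yl (9Z,12Z)-octadeca-9,12-dienoate (both carbinol epimers)
Conditions: immobilised Rhizomucor miehei lipase (a lipase selective for primary hydroxyl groups), 4 Å MS, MTBE/n-heptane 1:1, 35 °C, Ar, dark
Reagents that add atoms: none
Why: Lipase-catalysed esterification, in which the serine acyl-enzyme formed from linoleic acid should pass its acyl group to the unhindered primary hydroxyl far faster than to the secondary methyl carbinol, so the two chain ends are told apart without a protecting group, at neutral pH that leaves the skipped (Z,Z)-diene and the methylidene alone, with sieves removing water.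

Step 3
Reactants: 5 4-[(1S,2R)-2-(3-hydroxybutyl)-3,3-dimethylcyclobutyl]pent-4-en-1-yl (9Z,12Z)-octadeca-9,12-dienoate (both carbinol epimers)
Product: 6 4-[(1S,2R)-3,3-dimethyl-2-(3-oxobutyl)cyclobutyl]pent-4-en-1-yl (9Z,12Z)-octadeca-9,12-dienoate (target, IN0146)
Conditions: Dess–Martin periodinane (1.3 equiv), CH2Cl2, 0 °C → rt, Ar, dark; aq. Na2S2O3/NaHCO3
Reagents that add atoms: none
Why: Dess–Martin oxidation should convert both carbinol epimers into the one methyl ketone under non-basic, metal-free conditions to which the ester, the methylidene and the skipped diene are inert, and neither ring stereocentre is α to the new carbonyl.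

Compound list
1 | (−)-β-caryophyllene, (1R,4E,9S)-4,11,11-trimethyl-8-methylidenebicyclo[7.2.0]undec-4-ene | C/C1=C\CCC(=C)[C@H]2CC(C)(C)[C@@H]2CC1 | starting material
2 | 4-[(1S,2R)-2-(3-hydroperoxy-3-methoxybutyl)-3,3-dimethylcyclobutyl]pent-4-enal (epimers at the peroxy carbon) | C=C(CCC=O)[C@H]1CC(C)(C)[C@@H]1CCC(C)(OC)OO | intermediate
3 | 4-[(1R,4S)-4-(5-hydroxypent-1-en-2-yl)-2,2-dimethylcyclobutyl]butan-2-ol (both carbinol epimers) | C=C(CCCO)[C@H]1CC(C)(C)[C@@H]1CCC(C)O | intermediate
4 | (9Z,12Z)-octadeca-9,12-dienoic acid (linoleic acid) | CCCCC/C=C\C/C=C\CCCCCCCC(=O)O | starting material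
5 | 4-[(1S,2R)-2-(3-hydroxybutyl)-3,3-dimethylcyclobutyl]pent-4-en-1-yl (9Z,12Z)-octadeca-9,12-dienoate (both carbinol epimers) | C=C(CCCOC(=O)CCCCCCC/C=C\C/C=C\CCCCC)[C@H]1CC(C)(C)[C@@H]1CCC(C)O | intermediate
6 | 4-[(1S,2R)-3,3-dimethyl-2-(3-oxobutyl)cyclobutyl]pent-4-en-1-yl (9Z,12Z)-octadeca-9,12-dienoate (IN0146) | C=C(CCCOC(=O)CCCCCCC/C=C\C/C=C\CCCCC)[C@H]1CC(C)(C)[C@@H]1CCC(C)=O | target

Total step count: 3. Longest linear sequence: 3 steps (from 1).

Steps most likely to fail, with fallbacks

Step 1. The risk is over-oxidation: ozone may go on to the methylidene before the endocyclic alkene is fully consumed, or the two alkenes may not be told apart cleanly on scale. The fallback sets out from 1 and comes back to the route at 3. K2OsO4·2H2O (cat.) with N-methylmorpholine N-oxide in acetone/water should dihydroxylate the strained trisubstituted alkene first. The expected product is (1R,4R,5R,9S)-4,11,11-trimethyl-8-methylidenebicyclo[7.2.0]undecane-4,5-diol F1, a stable compound that can be freed from any tetraol before the ring is cut; attack from the other face would converge. NaIO4 in THF/water would then cleave the glycol to 4-[(1S,2R)-3,3-dimethyl-2-(3-oxobutyl)cyclobutyl]pent-4-enal F2, and NaBH4 in MeOH at 0 °C would reduce both carbonyl groups to 3.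

Step 2. The risk is loss of regioselectivity: the enzyme may also acylate the secondary carbinol of one epimer, or the esterification may stall. The fallback sets out from 3 (with 4) and comes back at 5. A Mitsunobu esterification (PPh3, diisopropyl azodicarboxylate, THF, 0 °C) activates the alcohol instead of the acid; the bulky alkoxyphosphonium should form at the primary carbinol only and be displaced there by the linoleate. It makes no new compound.

Step 3. The risk is radical autoxidation or Z/E isomerisation of the skipped diene during oxidation and work-up of the lipid. The fallback sets out from 3 and comes back at 6, bypassing 5, so that the oxidation is over before the diene arrives. Selective iodination of the primary hydroxyl (I2, PPh3, imidazole, CH2Cl2, 0 °C) should give 4-[(1R,4S)-4-(5-iodopent-1-en-2-yl)-2,2-dimethylcyclobutyl]butan-2-ol F3. Dess–Martin periodinane would oxidise it to 4-[(1R,4S)-4-(5-iodopent-1-en-2-yl)-2,2-dimethylcyclobutyl]butan-2-one F4. O-Alkylation of caesium linoleate (from 4 and Cs2CO3, DMF, rt) with F4 would then give 6 directly.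

Further compounds
F1 | step 1 | (1R,4R,5R,9S)-4,11,11-trimethyl-8-methylidenebicyclo[7.2.0]undecane-4,5-diol | C[C@@]1(O)CC[C@@H]2[C@H](CC2(C)C)C(=C)CC[C@H]1O
F2 | step 1 | 4-[(1S,2R)-3,3-dimethyl-2-(3-oxobutyl)cyclobutyl]pent-4-enal | C=C(CCC=O)[C@H]1CC(C)(C)[C@@H]1CCC(C)=O
F0 | step 2 | none | none
F3 | step 3 | 4-[(1R,4S)-4-(5-iodopent-1-en-2-yl)-2,2-dimethylcyclobutyl]butan-2-ol (both carbinol epimers) | C=C(CCCI)[C@H]1CC(C)(C)[C@@H]1CCC(C)O
F4 | step 3 | 4-[(1R,4S)-4-(5-iodopent-1-en-2-yl)-2,2-dimethylcyclobutyl]butan-2-one | C=C(CCCI)[C@H]1CC(C)(C)[C@@H]1CCC(C)=O
A1 | direct plan | (1R,6R)-7,7-dimethylbicyclo[4.2.0]octan-2-one (cis-fused) | O=C1CCC[C@@H]2[C@H]1CC2(C)C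
A2 | direct plan | 4-[(tert-butyldiphenylsilyl)oxy]-1-[(1R,2R)-2-(3,3-dimethoxypropyl)-3,3-dimethylcyclobutyl]butan-1-one (cis) | COC(OC)CC[C@@H]1[C@H](C(=O)CCCO[Si](c2ccccc2)(c2ccccc2)C(C)(C)C)CC1(C)C
A3 | direct plan | 4-[(tert-butyldiphenylsilyl)oxy]-1-[(1S,2R)-2-(3,3-dimethoxypropyl)-3,3-dimethylcyclobutyl]butan-1-one (trans) | COC(OC)CC[C@@H]1[C@@H](C(=O)CCCO[Si](c2ccccc2)(c2ccccc2)C(C)(C)C)CC1(C)C
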